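If Q in the flask could turn to D and never return, Q would drain away and D would end as the one product; if Q never turned, Q would end as the one product and D would not form.

| flask | E | X | remark | time |
|---|---|---|---|---|
| spring | 0.014 M (fed, over 50 min) | 26 µM | run made earlier; the fed solution adds 0.20 times the starting volume |  |
| dawn | 0.022 M (fed, over 50 min) | 26 µM | run made earlier; the fed solution adds 0.20 times the starting volume |  |
| dusk | 0.010 M (fed, over 50 min) | 13 µM | run made earlier; the fed solution adds 0.20 times the starting volume |  |
| flask | 0.010 M (fed, over 50 min) | 26 µM | the fed solution adds 0.20 times the starting volume | 10 h |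

- spring (time / h: D / %, Q / %): 2.00: 39.9, 54.3; 4.00: 58.1, 41.1; 6.00: 56.6, 39.9; 8.00: 57.2, 42.6
- dawn (time / h: D / %, Q / %): 0.667: 3.6, 21.2; 1.33: 7.7, 45.0; 3.00: 47.4, 46.5; 8.00: 56.4, 40.4
- dusk (time / h: D / %, Q / %): 0.667: 2.6, 18.5; 1.33: 7.5, 41.1; 3.00: 39.1, 54.5; 8.00: 57.7, 40.7

(standard deviation of a reading: 1 percentage point)

- D present at 10 h, in percent of the E charged
- Q present at 10 h, in percent of the E charged

- charges are per starting volume, the dose included; the dosed solution carries all of it
- percentages count the whole charge, also what has not yet gone in

The real flask had to lie between these extremes, and I looked for where by comparing two rates at one moment. With X held, Q goes to D at a rate that follows Q, and D comes back at a rate that follows D, so the forward rate wins while D over Q is small, as in dusk at 0.667 h, where that ratio read 0.141. As the ratio climbs the margin shrinks, and it closes at the stop ratio, the value of D over Q at which the two rates match (thermodynamic control), 1.39 as the mean of spring, dawn and dusk at 8.00 h.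

The flask holds the X of spring and less E, and spring's ratio already read 1.41 at 4.00 h. So I took the flask as stopped at 10 h. Dusk, with the same charge of E, read D and Q together as 98.4% of the charge at 8.00 h, and sharing that reading by the stop ratio gave me D 57.2% and Q 41.2%.

The forecast said D 57% and Q 41%, in the words “The plateau therefore doesn't depend on E charge, X loading or E:X ratio”. The flask gave D 57.4% and Q 41.0%.

    Q + X ⇌ D + X, rate k1*[X]*[Q] forward; the back reaction follows from the equilibrium constant (K = 1.40, k = 1300 M⁻¹ min⁻¹)
    E + X ⇌ L (K = 190 M⁻¹, k = 22000 M⁻¹ min⁻¹)
    L ⇌ J (K = 1.50, k = 660 min⁻¹)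
    2 J ⇌ Z, settled at all times (K = 12000 M⁻¹)
    J ⇌ X + Q (K = 0.0900 M, k = 15.0 min⁻¹)

D stopped short of the first extreme because D returns to Q: the run with that back reaction taken away ended with D at >99.9%, against 57.4% with it. The flask's own ratio was 1.40 at 10 h. I then carried the stop ratio to the neighbour flask with 6.5 × 10⁻⁵ M of X: sharing its D and Q, 98.4% together, by 1.39 gives D 57.1%, and that neighbour flask stood at 57.4%.

(The readings are calculated with constants of no real substance; the scatter is artificial.)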